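Labels: seven-membered ring C1(OAc)–C2–C3(CH3)–C7(H)–C8(OAr)–C9=C10(CH3); five-membered ring C3–C4–C5–C6(OH, iPr)–C7. Everything rests on the C3–C7 bond: C1–C2–C3(CH3)–C4–C5–C6 is the (S)-citronellol backbone, and its tertiary C3–H lies 1,5 to C7. A rhodium carbene at C7 inserts into that C–H bond with retention, which in one operation closes the five-membered ring, forms C3–C7 and creates the quaternary centre from the chiral pool. The precursor is acyclic diazo keto ester 13 (C8 ester, diazo C7, C6 ketone, silyl ether at C1). C7 is fixed afterwards by hydrogenation under dynamic kinetic resolution; the seven-membered ring is closed last at C10–C1.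

Key step: step 5

Remark: 15 is assumed to epimerise at C7 through its enol much faster than it is hydrogenated, as α-monosubstituted β-keto esters generally do, and step 6 depends on this (TBS = tert-butyldimethylsilyl, TES = triethylsilyl).

Step 1
Reactants: 1 (S)-citronellol; 2 tert-butyldimethylsilyl chloride
Product: 3 tert-butyl{[(3S)-3,7-dimethyloct-6-en-1-yl]oxy}dimethylsilane
Conditions: TBSCl, imidazole, CH2Cl2, 0 °C → rt
Reagents that add atoms: tert-butyldimethylsilyl chloride, CC(C)(C)[Si](C)(C)Cl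
Why: Imidazole-promoted silyl ether formation at the primary alcohol is routine and touches neither the C3 stereocentre nor the alkene.

Step 2
Reactants: 3 silyl ether; 4 ozone; 5 sodium chlorite (NaClO2)
Product: 7 (4S)-6-[(tert-butyldimethylsilyl)oxy]-4-methylhexanoic acid, via aldehyde 6 (not isolated)
Conditions: O3, NaHCO3, CH2Cl2/MeOH, −78 °C; Me2S, −78 °C → rt; concentrate; NaClO2, NaH2PO4, 2-methyl-2-butene, tBuOH/H2O, rt
Reagents that add atoms: ozone, [O-][O+]=O; sodium chlorite, [Na+].[O-]Cl=O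
Why: Ozonolysis of the trisubstituted alkene with reductive work-up followed by Pinnick oxidation of the crude aldehyde should give the acid under buffered conditions that spare the silyl ether, the stereocentre being remote from every reacting atom.

Step 3
Reactants: 7 acid; 8 Meldrum's acid; 9 methanol
Product: 11 methyl (6S)-8-[(tert-butyldimethylsilyl)oxy]-6-methyl-3-oxooctanoate, via acyl Meldrum's acid 10 (not isolated)
Conditions: Meldrum's acid, DCC, DMAP, CH2Cl2, 0 °C → rt; filter, cold aq. citric acid wash; MeOH, reflux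
Reagents that add atoms: Meldrum's acid, CC1(C)OC(=O)CC(=O)O1; methanol, CO
Why: Oikawa–Yonemitsu homologation, in which carbodiimide-mediated C-acylation of Meldrum's acid and methanolysis with loss of acetone and CO2 give the β-keto ester that carries C7 and C8.

Step 4
Reactants: 11 β-keto ester; 12 4-acetamidobenzenesulfonyl azide
Product: 13 methyl (6S)-8-[(tert-butyldimethylsilyl)oxy]-2-diazo-6-methyl-3-oxooctanoate
Conditions: p-ABSA, Et3N, MeCN, 0 °C → rt
Reagents that add atoms: 4-acetamidobenzenesulfonyl azide, CC(=O)Nc1ccc(cc1)S(=O)(=O)N=[N+]=[N-]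
Why: Regitz diazo transfer to the doubly activated methylene proceeds readily with a sulfonyl azide and a tertiary amine base.

Step 5
Reactants: 13 diazo keto ester
Product: 15 methyl (1R,2R)-2-{2-[(tert-butyldimethylsilyl)oxy]ethyl}-2-methyl-5-oxocyclopentane-1-carboxylate (C8 ester cis to the C3 methyl; equilibrating at C7 with its epimer and enol), via Rh2(OAc)4-bound carbene 14 (not isolated)
Conditions: Rh2(OAc)4 (1 mol %), CH2Cl2, rt, slow addition of 13
Reagents that add atoms: none
Why: Rh2(OAc)4 (divalent rhodium) expels N2 from 13 to give the electrophilic acceptor/acceptor carbene 14 at C7, which inserts into the C3–H bond through a concerted three-centre transition state with hydride-transfer character. The closest known reaction type is the dirhodium-catalysed intramolecular 1,5 C–H insertion of α-diazo β-keto esters, a standard cyclopentanone synthesis. The five-membered ring C3–C4–C5–C6–C7 closes by 1,5-insertion, the carbene carbon C7 bonding to C3 through a chair-like six-centre array that includes the migrating hydrogen. C3 is formed with retention because the new C–C bond forms on the face the hydrogen leaves, so the (S) methine of the chiral pool becomes the (R) quaternary centre, whereas C7 is created between two carbonyls, stays epimerisable and is fixed only in step 6. The step needs site selectivity for C3–H over the C2, C4 and methyl C–H bonds, which is secured by the preference for five-membered closure and by C3–H being the only tertiary, most electron-rich C–H within reach. Slow addition of 13 keeps the carbene from dimerising.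

Step 6
Reactants: 15 cyclopentanone keto ester
Product: 16 methyl (1R,2R,5R)-2-{2-[(tert-butyldimethylsilyl)oxy]ethyl}-5-hydroxy-2-methylcyclopentane-1-carboxylate
Conditions: H2 (50–100 atm), RuCl2[(R)-BINAP] (1 mol %), CH2Cl2, 50 °C
Reagents that add atoms: none
Why: Noyori hydrogenation under dynamic kinetic resolution, in which the C7 epimers interconvert through the enol while RuCl2[(R)-BINAP] selects the ketone face and cyclic β-keto esters react in the anti mode, so the C6 hydroxyl and the ester should emerge trans with C8 cis to the C3 methyl and trans to the C2 arm.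

Step 7
Reactants: 16 hydroxy ester
Product: 17 (1R,2S,3R)-3-{2-[(tert-butyldimethylsilyl)oxy]ethyl}-2-(hydroxymethyl)-3-methylcyclopentan-1-ol
Conditions: LiAlH4, THF, 0 °C
Reagents that add atoms: none
Why: Hydride reduction of the ester gives the 1,3-diol, the C6 alkoxide formed first shielding C7 from epimerisation.

Step 8
Reactants: 17 diol; 18 chlorotriethylsilane
Product: 19 (1R,2S,3R)-3-{2-[(tert-butyldimethylsilyl)oxy]ethyl}-3-methyl-2-{[(triethylsilyl)oxy]methyl}cyclopentan-1-ol
Conditions: TESCl (1.05 equiv), imidazole, CH2Cl2, −78 → −40 °C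
Reagents that add atoms: chlorotriethylsilane, CC[Si](Cl)(CC)CC
Why: Silyl ether formation at low temperature should select the primary C8 hydroxyl over the ring secondary hydroxyl on steric grounds.

Step 9
Reactants: 19 TES ether
Product: 20 (2S,3R)-3-{2-[(tert-butyldimethylsilyl)oxy]ethyl}-3-methyl-2-{[(triethylsilyl)oxy]methyl}cyclopentan-1-one
Conditions: Dess–Martin periodinane, NaHCO3, CH2Cl2, 0 °C → rt; crude product used directly
Reagents that add atoms: none
Why: Dess–Martin oxidation under buffered, non-basic conditions returns the C6 ketone without epimerising C7 or eliminating the β-silyloxy group.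

Step 10
Reactants: 20 ketone; 21 isopropylmagnesium chloride
Product: 23 (1R,2S,3R)-3-{2-[(tert-butyldimethylsilyl)oxy]ethyl}-2-(hydroxymethyl)-3-methyl-1-(propan-2-yl)cyclopentan-1-ol, via TES ether 22 (not isolated)
Conditions: iPrMgCl, CeCl3 (anhydrous), THF, −78 → 0 °C; aq. NH4Cl; crude, PPTS, MeOH, 0 °C
Reagents that add atoms: isopropylmagnesium chloride, CC(C)[Mg]Cl
Why: Imamoto organocerium 1,2-addition, which suppresses enolisation and β-hydride reduction, should occur on the ketone face anti to the adjacent C7 silyloxymethyl group, placing isopropyl cis to H7 and the C6 hydroxyl cis to C8 and the C3 methyl, after which mild acid methanolysis cleaves the primary TES ether and leaves the TBS ether.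

Step 11
Reactants: 23 diol
Product: 24 (1R,2R,5R)-2-{2-[(tert-butyldimethylsilyl)oxy]ethyl}-5-hydroxy-2-methyl-5-(propan-2-yl)cyclopentane-1-carbaldehyde
Conditions: Dess–Martin periodinane, NaHCO3, CH2Cl2, 0 °C; used at once
Reagents that add atoms: none
Why: Dess–Martin oxidation converts the primary alcohol to the C8 aldehyde while the tertiary hydroxyl is inert, and the neutral medium avoids retro-aldol cleavage, dehydration or C7 epimerisation of the β-hydroxy aldehyde.

Step 12
Reactants: 24 aldehyde; 25 1-propynylmagnesium bromide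
Product: 26 (1R,2S,3R)-3-{2-[(tert-butyldimethylsilyl)oxy]ethyl}-2-[(1R)-1-hydroxybut-2-yn-1-yl]-3-methyl-1-(propan-2-yl)cyclopentan-1-ol
Conditions: MeC≡CMgBr (3 equiv), CH2Cl2/THF, −78 °C
Reagents that add atoms: 1-propynylmagnesium bromide, CC#C[Mg]Br
Why: Chelation-controlled (Cram chelate) Grignard addition, in which the magnesium alkoxide at the cis C6 oxygen binds the aldehyde oxygen in a six-membered chelate and the alkynyl group enters from the H7 side, away from the quaternary C3, which should give the (R)-carbinol at C8.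

Step 13
Reactants: 26 propargylic alcohol; 27 iodine
Product: 29 (1R,2S,3R)-3-{2-[(tert-butyldimethylsilyl)oxy]ethyl}-2-[(1R,2Z)-1-hydroxy-3-iodobut-2-en-1-yl]-3-methyl-1-(propan-2-yl)cyclopentan-1-ol, via cyclic alkenylalanate 28 (not isolated)
Conditions: NaAlH2(OCH2CH2OMe)2 (Red-Al), THF, 0 °C → rt; EtOAc; I2, THF, −78 → 0 °C
Reagents that add atoms: iodine, [I][I]
Why: Hydroxyl-directed trans-hydroalumination of the propargylic alcohol delivers hydride to C9 and aluminium to C10 within a five-membered alkoxyalanate, and iodinolysis with retention should give the (Z)-vinyl iodide with iodine cis to C8, the geometry the ring alkene needs.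

Step 14
Reactants: 29 vinyl iodide diol; 30 4-acetoxybenzoyl chloride
Product: 31 (1R,2Z)-1-[(1S,2R,5R)-2-{2-[(tert-butyldimethylsilyl)oxy]ethyl}-5-hydroxy-2-methyl-5-(propan-2-yl)cyclopentyl]-3-iodobut-2-en-1-yl 4-(acetyloxy)benzoate
Conditions: 4-acetoxybenzoyl chloride, Et3N, DMAP, CH2Cl2, 0 °C → rt
Reagents that add atoms: 4-acetoxybenzoyl chloride, CC(=O)Oc1ccc(cc1)C(Cl)=O
Why: DMAP-catalysed acylation esterifies the secondary allylic C8 hydroxyl while the hindered tertiary C6 hydroxyl stays free, and brings in the aryl ester with its phenol masked as an acetate.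

Step 15
Reactants: 31 aryl ester
Product: 32 (1R,2Z)-1-[(1S,2R,5R)-2-hydroxy-5-(2-hydroxyethyl)-5-methyl-2-(propan-2-yl)cyclopentyl]-3-iodobut-2-en-1-yl 4-(acetyloxy)benzoate
Conditions: HF·pyridine, pyridine, THF, 0 °C → rt
Reagents that add atoms: none
Why: Fluoride-mediated desilylation removes the primary TBS ether under buffered conditions that leave the aryl acetate, the allylic ester, the vinyl iodide and the tertiary alcohol untouched.

Step 16
Reactants: 32 primary alcohol
Product: 33 (1R,2Z)-1-[(1S,2R,5R)-2-hydroxy-5-methyl-5-(2-oxoethyl)-2-(propan-2-yl)cyclopentyl]-3-iodobut-2-en-1-yl 4-(acetyloxy)benzoate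
Conditions: Dess–Martin periodinane, NaHCO3, CH2Cl2, 0 °C → rt
Reagents that add atoms: none
Why: Dess–Martin oxidation gives the C1 aldehyde, and because the C6 hydroxyl lies on the ring face opposite the C2 arm no lactol can form to mask it.

Step 17
Reactants: 33 iodo aldehyde
Product: 34 (3R,3aS,4S,7S,8aR)-3,7-dihydroxy-6,8a-dimethyl-3-(propan-2-yl)-1,2,3,3a,4,7,8,8a-octahydroazulen-4-yl 4-(acetyloxy)benzoate
Conditions: CrCl2 (8 equiv), NiCl2 (2 mol %), DMSO, rt, 0.005 M
Reagents that add atoms: none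
Why: Intramolecular Nozaki–Hiyama–Kishi reaction, in which zerovalent nickel inserts into the C10–I bond, transmetalation gives a trivalent alkenylchromium that adds only to the C1 aldehyde (7-exo-trig closure with retention of alkene geometry), and the chromium alkoxide is expected to sit pseudo-equatorial on the forming trans-fused cycloheptene, away from the axial C3 methyl, which should give the (S)-carbinol at C1 cis to the C8 ester.

Step 18
Reactants: 34 allylic alcohol; 35 acetic anhydride
Product: 36 (3R,3aS,4S,7S,8aR)-7-(acetyloxy)-3-hydroxy-6,8a-dimethyl-3-(propan-2-yl)-1,2,3,3a,4,7,8,8a-octahydroazulen-4-yl 4-(acetyloxy)benzoate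
Conditions: Ac2O, pyridine, DMAP (cat.), CH2Cl2, 0 °C → rt
Reagents that add atoms: acetic anhydride, CC(=O)OC(C)=O
Why: DMAP-catalysed acetylation of the secondary allylic alcohol is standard, the tertiary C6 hydroxyl being too hindered to react.

Step 19
Reactants: 36 diacetate
Product: 37 (3R,3aS,4S,7S,8aR)-7-(acetyloxy)-3-hydroxy-6,8a-dimethyl-3-(propan-2-yl)-1,2,3,3a,4,7,8,8a-octahydroazulen-4-yl 4-hydroxybenzoate (target)
Conditions: pyrrolidine (1.5 equiv), CH2Cl2, 0 °C
Reagents that add atoms: none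
Why: Chemoselective aminolysis of the activated aryl acetate (phenoxide leaving group) by a secondary amine should free the phenol, while the alkyl acetate at C1 and the aryl ester at C8 have alkoxide leaving groups and do not react.

Compound list
1 | (S)-citronellol | C[C@@H](CCC=C(C)C)CCO | starting material
2 | tert-butyldimethylsilyl chloride | CC(C)(C)[Si](C)(C)Cl | starting material
3 | tert-butyl{[(3S)-3,7-dimethyloct-6-en-1-yl]oxy}dimethylsilane | C[C@@H](CCC=C(C)C)CCO[Si](C)(C)C(C)(C)C | intermediate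
4 | ozone | [O-][O+]=O | starting material
5 | sodium chlorite (NaClO2) | [Na+].[O-]Cl=O | starting material
6 | (4S)-6-[(tert-butyldimethylsilyl)oxy]-4-methylhexanal | O=CCC[C@H](C)CCO[Si](C)(C)C(C)(C)C | intermediate (not isolated)
7 | (4S)-6-[(tert-butyldimethylsilyl)oxy]-4-methylhexanoic acid | OC(=O)CC[C@H](C)CCO[Si](C)(C)C(C)(C)C | intermediate
8 | Meldrum's acid | CC1(C)OC(=O)CC(=O)O1 | starting material
9 | methanol | CO | starting material
10 | 5-{(4S)-6-[(tert-butyldimethylsilyl)oxy]-4-methylhexanoyl}-2,2-dimethyl-1,3-dioxane-4,6-dione (drawn as keto form) | CC1(C)OC(=O)C(C(=O)CC[C@H](C)CCO[Si](C)(C)C(C)(C)C)C(=O)O1 | intermediate (not isolated)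
11 | methyl (6S)-8-[(tert-butyldimethylsilyl)oxy]-6-methyl-3-oxooctanoate | COC(=O)CC(=O)CC[C@H](C)CCO[Si](C)(C)C(C)(C)C | intermediate
12 | 4-acetamidobenzenesulfonyl azide | CC(=O)Nc1ccc(cc1)S(=O)(=O)N=[N+]=[N-] | starting material
13 | methyl (6S)-8-[(tert-butyldimethylsilyl)oxy]-2-diazo-6-methyl-3-oxooctanoate | COC(=O)C(=[N+]=[N-])C(=O)CC[C@H](C)CCO[Si](C)(C)C(C)(C)C | intermediate
14 | Rh2(OAc)4-bound carbene at C7 of the (6S) keto ester (only the carbene carbon and one rhodium are drawn) | COC(=O)C(=[Rh])C(=O)CC[C@H](C)CCO[Si](C)(C)C(C)(C)C | intermediate (not isolated)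
15 | methyl (1R,2R)-2-{2-[(tert-butyldimethylsilyl)oxy]ethyl}-2-methyl-5-oxocyclopentane-1-carboxylate | CC(C)(C)[Si](C)(C)OCC[C@@]1(C)CCC(=O)[C@@H]1C(=O)OC | intermediate
16 | methyl (1R,2R,5R)-2-{2-[(tert-butyldimethylsilyl)oxy]ethyl}-5-hydroxy-2-methylcyclopentane-1-carboxylate | CC(C)(C)[Si](C)(C)OCC[C@@]1(C)CC[C@@H](O)[C@@H]1C(=O)OC | intermediate
17 | (1R,2S,3R)-3-{2-[(tert-butyldimethylsilyl)oxy]ethyl}-2-(hydroxymethyl)-3-methylcyclopentan-1-ol | CC(C)(C)[Si](C)(C)OCC[C@@]1(C)CC[C@@H](O)[C@@H]1CO | intermediate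
18 | chlorotriethylsilane | CC[Si](Cl)(CC)CC | starting material
19 | (1R,2S,3R)-3-{2-[(tert-butyldimethylsilyl)oxy]ethyl}-3-methyl-2-{[(triethylsilyl)oxy]methyl}cyclopentan-1-ol | CC(C)(C)[Si](C)(C)OCC[C@@]1(C)CC[C@@H](O)[C@@H]1CO[Si](CC)(CC)CC | intermediate
20 | (2S,3R)-3-{2-[(tert-butyldimethylsilyl)oxy]ethyl}-3-methyl-2-{[(triethylsilyl)oxy]methyl}cyclopentan-1-one | CC(C)(C)[Si](C)(C)OCC[C@@]1(C)CCC(=O)[C@@H]1CO[Si](CC)(CC)CC | intermediate
21 | isopropylmagnesium chloride | CC(C)[Mg]Cl | starting material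
22 | (1R,2S,3R)-3-{2-[(tert-butyldimethylsilyl)oxy]ethyl}-3-methyl-1-(propan-2-yl)-2-{[(triethylsilyl)oxy]methyl}cyclopentan-1-ol | CC(C)(C)[Si](C)(C)OCC[C@@]1(C)CC[C@@](O)(C(C)C)[C@@H]1CO[Si](CC)(CC)CC | intermediate (not isolated)
23 | (1R,2S,3R)-3-{2-[(tert-butyldimethylsilyl)oxy]ethyl}-2-(hydroxymethyl)-3-methyl-1-(propan-2-yl)cyclopentan-1-ol | CC(C)(C)[Si](C)(C)OCC[C@@]1(C)CC[C@@](O)(C(C)C)[C@@H]1CO | intermediate
24 | (1R,2R,5R)-2-{2-[(tert-butyldimethylsilyl)oxy]ethyl}-5-hydroxy-2-methyl-5-(propan-2-yl)cyclopentane-1-carbaldehyde | CC(C)(C)[Si](C)(C)OCC[C@@]1(C)CC[C@@](O)(C(C)C)[C@@H]1C=O | intermediate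
25 | 1-propynylmagnesium bromide | CC#C[Mg]Br | starting material
26 | (1R,2S,3R)-3-{2-[(tert-butyldimethylsilyl)oxy]ethyl}-2-[(1R)-1-hydroxybut-2-yn-1-yl]-3-methyl-1-(propan-2-yl)cyclopentan-1-ol | CC(C)(C)[Si](C)(C)OCC[C@@]1(C)CC[C@@](O)(C(C)C)[C@@H]1[C@@H](O)C#CC | intermediate
27 | iodine | [I][I] | starting material
28 | sodium cyclic alkenylalanate of 26 (O–Al–C10 five-membered ring; tertiary hydroxyl drawn free) | CC(C)(C)[Si](C)(C)OCC[C@@]1(C)CC[C@@](O)(C(C)C)[C@@H]1[C@H]2O[Al-](OCCOC)(OCCOC)C(C)=C2.[Na+] | intermediate (not isolated)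
29 | (1R,2S,3R)-3-{2-[(tert-butyldimethylsilyl)oxy]ethyl}-2-[(1R,2Z)-1-hydroxy-3-iodobut-2-en-1-yl]-3-methyl-1-(propan-2-yl)cyclopentan-1-ol | CC(C)(C)[Si](C)(C)OCC[C@@]1(C)CC[C@@](O)(C(C)C)[C@@H]1[C@@H](O)/C=C(/C)I | intermediate
30 | 4-acetoxybenzoyl chloride | CC(=O)Oc1ccc(cc1)C(Cl)=O | starting material
31 | (1R,2Z)-1-[(1S,2R,5R)-2-{2-[(tert-butyldimethylsilyl)oxy]ethyl}-5-hydroxy-2-methyl-5-(propan-2-yl)cyclopentyl]-3-iodobut-2-en-1-yl 4-(acetyloxy)benzoate | CC(C)(C)[Si](C)(C)OCC[C@@]1(C)CC[C@@](O)(C(C)C)[C@@H]1[C@@H](OC(=O)c1ccc(OC(C)=O)cc1)/C=C(/C)I | intermediate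
32 | (1R,2Z)-1-[(1S,2R,5R)-2-hydroxy-5-(2-hydroxyethyl)-5-methyl-2-(propan-2-yl)cyclopentyl]-3-iodobut-2-en-1-yl 4-(acetyloxy)benzoate | OCC[C@@]1(C)CC[C@@](O)(C(C)C)[C@@H]1[C@@H](OC(=O)c1ccc(OC(C)=O)cc1)/C=C(/C)I | intermediate
33 | (1R,2Z)-1-[(1S,2R,5R)-2-hydroxy-5-methyl-5-(2-oxoethyl)-2-(propan-2-yl)cyclopentyl]-3-iodobut-2-en-1-yl 4-(acetyloxy)benzoate | O=CC[C@@]1(C)CC[C@@](O)(C(C)C)[C@@H]1[C@@H](OC(=O)c1ccc(OC(C)=O)cc1)/C=C(/C)I | intermediate
34 | (3R,3aS,4S,7S,8aR)-3,7-dihydroxy-6,8a-dimethyl-3-(propan-2-yl)-1,2,3,3a,4,7,8,8a-octahydroazulen-4-yl 4-(acetyloxy)benzoate | O[C@H]1C[C@@]2(C)CC[C@@](O)(C(C)C)[C@@H]2[C@@H](OC(=O)c2ccc(OC(C)=O)cc2)C=C1C | intermediate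
35 | acetic anhydride | CC(=O)OC(C)=O | starting material
36 | (3R,3aS,4S,7S,8aR)-7-(acetyloxy)-3-hydroxy-6,8a-dimethyl-3-(propan-2-yl)-1,2,3,3a,4,7,8,8a-octahydroazulen-4-yl 4-(acetyloxy)benzoate | CC(=O)O[C@H]1C[C@@]2(C)CC[C@@](O)(C(C)C)[C@@H]2[C@@H](OC(=O)c2ccc(OC(C)=O)cc2)C=C1C | intermediate
37 | (3R,3aS,4S,7S,8aR)-7-(acetyloxy)-3-hydroxy-6,8a-dimethyl-3-(propan-2-yl)-1,2,3,3a,4,7,8,8a-octahydroazulen-4-yl 4-hydroxybenzoate | CC(=O)O[C@H]1C[C@@]2(C)CC[C@@](O)(C(C)C)[C@@H]2[C@@H](OC(=O)c2ccc(O)cc2)C=C1C | target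

Total step count: 19. Longest linear sequence: 19 steps (the route is fully linear from 1).

Steps most likely to fail

Step 17. What may go wrong: the two faces of the C1 aldehyde are discriminated poorly during ring closure, so the C1 carbinol forms as a mixture of epimers. The fallback sets out from 33 and comes back at 34. The cyclisation is run as before, and the mixture of 34 and its C1 epimer (3R,3aS,4S,7R,8aR)-3,7-dihydroxy-6,8a-dimethyl-3-(propan-2-yl)-1,2,3,3a,4,7,8,8a-octahydroazulen-4-yl 4-(acetyloxy)benzoate F6 is oxidised with Dess–Martin periodinane to the enone (3R,3aS,4S,8aR)-3-hydroxy-6,8a-dimethyl-7-oxo-3-(propan-2-yl)-1,2,3,3a,4,7,8,8a-octahydroazulen-4-yl 4-(acetyloxy)benzoate F7, in which C1 is no longer stereogenic. Corey–Bakshi–Shibata reduction with the (R)-configured methyl oxazaborolidine and BH3·SMe2 at low temperature, with the methyl-bearing alkenyl carbon C10 as the large group, should deliver hydride to the face that returns 34. C1 is then set by the reagent and not by the ring.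

Step 12. What may go wrong: chelation is lost and the addition runs through an open Felkin–Anh-type transition state, giving a mixture at C8. The fallback sets out from 24 and comes back at 26. The addition is carried out without relying on its selectivity, and the mixture of 26 and its C8 epimer (1R,2S,3R)-3-{2-[(tert-butyldimethylsilyl)oxy]ethyl}-2-[(1S)-1-hydroxybut-2-yn-1-yl]-3-methyl-1-(propan-2-yl)cyclopentan-1-ol F4 is oxidised with Dess–Martin periodinane to the ynone 1-[(1R,2R,5R)-2-{2-[(tert-butyldimethylsilyl)oxy]ethyl}-5-hydroxy-2-methyl-5-(propan-2-yl)cyclopentyl]but-2-yn-1-one F5. Transfer hydrogenation with RuCl[(R,R)-TsDPEN](p-cymene) in 2-propanol without added base, a reagent-controlled reduction of alkynyl ketones, should then give the (R)-propargylic alcohol 26.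

Step 6. What may go wrong: the hindered ketone is hydrogenated slowly, or the catalyst does not fully control which C7 epimer is reduced. The fallback sets out from 15 and comes back at 20. NaBH4 in MeOH at low temperature reduces 15 without a catalyst, hydride entering anti to the ester to give mainly cis hydroxy esters such as methyl (1R,2R,5S)-2-{2-[(tert-butyldimethylsilyl)oxy]ethyl}-5-hydroxy-2-methylcyclopentane-1-carboxylate F1. LiAlH4 then gives (1S,2S,3R)-3-{2-[(tert-butyldimethylsilyl)oxy]ethyl}-2-(hydroxymethyl)-3-methylcyclopentan-1-ol F2, and at this stage the diols of the wrong C7 series are removed by chromatography. Selective silylation with TESCl gives (1S,2S,3R)-3-{2-[(tert-butyldimethylsilyl)oxy]ethyl}-3-methyl-2-{[(triethylsilyl)oxy]methyl}cyclopentan-1-ol F3, and Dess–Martin oxidation erases the C6 carbinol centre and returns ketone 20. In this variant C7 is sorted by separation instead of being set by the catalyst.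

Further compounds
F1 | step 6 | methyl (1R,2R,5S)-2-{2-[(tert-butyldimethylsilyl)oxy]ethyl}-5-hydroxy-2-methylcyclopentane-1-carboxylate | CC(C)(C)[Si](C)(C)OCC[C@@]1(C)CC[C@H](O)[C@@H]1C(=O)OC
F2 | step 6 | (1S,2S,3R)-3-{2-[(tert-butyldimethylsilyl)oxy]ethyl}-2-(hydroxymethyl)-3-methylcyclopentan-1-ol | CC(C)(C)[Si](C)(C)OCC[C@@]1(C)CC[C@H](O)[C@@H]1CO
F3 | step 6 | (1S,2S,3R)-3-{2-[(tert-butyldimethylsilyl)oxy]ethyl}-3-methyl-2-{[(triethylsilyl)oxy]methyl}cyclopentan-1-ol | CC(C)(C)[Si](C)(C)OCC[C@@]1(C)CC[C@H](O)[C@@H]1CO[Si](CC)(CC)CC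
F4 | step 12 | (1R,2S,3R)-3-{2-[(tert-butyldimethylsilyl)oxy]ethyl}-2-[(1S)-1-hydroxybut-2-yn-1-yl]-3-methyl-1-(propan-2-yl)cyclopentan-1-ol | CC(C)(C)[Si](C)(C)OCC[C@@]1(C)CC[C@@](O)(C(C)C)[C@@H]1[C@H](O)C#CC
F5 | step 12 | 1-[(1R,2R,5R)-2-{2-[(tert-butyldimethylsilyl)oxy]ethyl}-5-hydroxy-2-methyl-5-(propan-2-yl)cyclopentyl]but-2-yn-1-one | CC(C)(C)[Si](C)(C)OCC[C@@]1(C)CC[C@@](O)(C(C)C)[C@@H]1C(=O)C#CC
F6 | step 17 | (3R,3aS,4S,7R,8aR)-3,7-dihydroxy-6,8a-dimethyl-3-(propan-2-yl)-1,2,3,3a,4,7,8,8a-octahydroazulen-4-yl 4-(acetyloxy)benzoate | O[C@@H]1C[C@@]2(C)CC[C@@](O)(C(C)C)[C@@H]2[C@@H](OC(=O)c2ccc(OC(C)=O)cc2)C=C1C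
F7 | step 17 | (3R,3aS,4S,8aR)-3-hydroxy-6,8a-dimethyl-7-oxo-3-(propan-2-yl)-1,2,3,3a,4,7,8,8a-octahydroazulen-4-yl 4-(acetyloxy)benzoate | O=C1C[C@@]2(C)CC[C@@](O)(C(C)C)[C@@H]2[C@@H](OC(=O)c2ccc(OC(C)=O)cc2)C=C1C
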